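# Synthesis design for ebenfuran VI (compound 20) by carbenoid C–H insertion

## The problem

The target, ebenfuran VI (20), is an achiral 2-aryl-1-benzofuran-3-carbaldehyde. Its furan ring is fully substituted, and the benzo ring carries a hydroxyl at C4, a 3-hydroxy-3-methylbutyl chain at C5 and a methoxy group at C6, leaving only C7–H. The benzo ring is a phloroglucinol core whose three oxygens must be told apart: one becomes O1 of the furan, one stays a free phenol peri to the formyl group, one is a methyl ether, and the chain must sit between the last two. There is no stereocentre, so no stereocontrol is needed, but any stereocentre made on the way has to be erased by aromatization. The formyl group at C3 lies between the C2 aryl group and the C4 oxygen; a late electrophilic formylation would have to beat the free C7 position in a crowded peri environment, so the formyl carbon is better carried from the start. The fragile features are the tertiary alcohol (under acid it eliminates or closes a 2,2-dimethylchroman ring onto the C4 phenol), the electron-rich phenols and the aldehyde. The feature that opens the route is the C2–C3 bond. C2 is bound to O1 and to the electron-rich aryl ring, so in an open-chain precursor it is the methylene of an aryl benzyl ether on O1. C3 is bound to C3a and to the formyl carbon, so it can be an aryl(methoxycarbonyl)carbene, and the five atoms C3, C3a, C7a, O1 and C2 are then placed for a 1,5 C–H insertion.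

## Retrosynthesis

**End game, 20 back to 17.** No skeletal bond is cut. The phenolic triisopropylsilyl ether and the tertiary triethylsilyl ether of 19 are removed together by fluoride, which never exposes the tertiary alcohol and the C4 phenol to acid. Aldehyde 19 is the oxidation product of benzylic alcohol 18, and 18 comes from benzofuran ester 17 by a hydride reduction that also cleaves the C4 pivalate. Carrying the formyl carbon as an ester is preferred to formylating a finished benzofuran. The forward steps need only chemoselective redox changes at one carbon.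

**17 back to 16.** Adding hydrogen to C2 and C3 leads to dihydrobenzofuran 16. Connectivity is unchanged, but C2 and C3 become sp3 carbons, which makes the next cut possible. The forward step is a dehydrogenation that starts at C2–H, activated by O1 and the electron-rich aryl group. Both stereocentres of 16 vanish, so 16 may be any mixture of isomers.

**16 back to 15 (key cut, C2–C3).** Cutting C2–C3 gives diazo ester 15, in which the two halves are joined only by the O1–CH2 ether link. The neighbouring cuts are less attractive. An O1–C2 cut needs a leaving group on a very ionizable benzylic carbon. A C2–aryl cut leaves the hard part, the pentasubstituted benzofuran core, unsolved. The forward reaction must insert the carbene only into the ether CH2. This is secured by placing a pivalate, which has no C–H within reach, on the other ortho oxygen and by silylating the chain alcohol.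

**15 back to 14, then 10 and 13.** The diazo group of 15 is traced to the methylene of arylacetate 14 (diazo transfer). Cutting the O1–CH2 ether bond of 14 gives phenol 10 and benzylic alcohol 13, which are joined by a redox condensation. Alkylation with the corresponding benzylic halide is avoided because a 2,4-dioxygenated benzyl halide stores poorly. Alcohol 13 comes in two steps from aldehyde 11 through silyl ether 12. The ether is formed only after every step that uses hydrogen or acid, since the electron-rich benzyl ether would survive neither.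

**10 back to 8, then 5 and 7.** The C5 chain is cut at the aryl–carbon bond, giving aryl iodide 5 and alkyne 7 (the silyl ether of 6). Hydrogenation of the coupling product 8 saturates the chain (9) and then removes the temporary benzyl ether on the future O1, which frees exactly the oxygen that must receive 13. Iodide 5 carries a pivalate, not a free phenol, because an ortho-iodophenol would close a furan onto the alkyne during coupling.

**5 back to 4, 3, 2 and 1.** The acetic ester arm of 5 has the same two carbons as the acetyl group of 4, with the aryl group moved from the carbonyl carbon to the methyl carbon (oxidative 1,2-aryl shift). This is preferred to a sulfur/amine homologation, which neither the pivalate nor the iodide would survive, and it is placed before the acid-sensitive chain is introduced. Pivalate 4 comes from iodophenol 3, and 3 from monobenzyl ether 2. The three oxygens are told apart at this point. Symmetrical 1 can give only one monoether 2, and the remaining chelated hydroxyl of 2 directs iodine to its own ortho position. The chain therefore ends up next to the oxygen that becomes the C4 phenol, and the benzyl group marks the oxygen that becomes O1. Commercial 1 already holds the three oxygens, the methyl ether and the carbon substituent at the future C3a.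

## Roads not taken

**Alternative 1: ring switch of a spiro-epoxide lactone.** The cut is O1–C2. The precursor is spiro-epoxide A2, in which O1 is locked in a five-membered lactone and C2 is the benzylic epoxide carbon. In the forward step, methoxide in methanol opens the lactone to the methyl ester, the freed phenoxide attacks the epoxide at the benzylic carbon (5-exo-tet), and acid eliminates water from the resulting tertiary alcohol to give ester A1.

- Merits: only ionic chemistry, no diazo compound and no rhodium. The furan emerges aromatic, so a dehydrogenation is saved. The C3 ester is at the oxidation level of 17, so the end game would be as short as the chosen one.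
- Weak points: A2 derives from the same crowded arylacetic acid skeleton as 5, so the homologation problem is not avoided. Building A2 needs an aldol-type condensation beside the peri benzyloxy group and then epoxidation of a hindered, electron-poor alkene, where a nucleophilic peroxide also threatens the aryl lactone. The closing acid treatment acts on A1, whose tertiary alcohol is free and prone to elimination. Two benzyl ethers must finally be hydrogenolysed in the presence of an aldehyde, or earlier with extra steps.
- Comparison: this road is the better one in hazard and on scale. The chosen plan sets against it a ring closure under neutral conditions that needs neither an alkene of defined geometry nor an epoxide, and protecting groups that leave in steps needed anyway.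

**Alternative 2: benzannulation that builds the benzo ring.** The benzo ring is made last. The cut passes through C7–C7a, C6–C7, C4–C5 and C3a–C4 and leads to furyl diazoketone A4 and ynol ether A5. In the forward step (Danheiser benzannulation), irradiation triggers a Wolff rearrangement of A4, the resulting ketene adds to A5 in a [2+2] cycloaddition, and on heating the four-membered ring opens and recloses by 6π electrocyclization onto the furan. This delivers phenol A3 with the C3 carbon as a dioxolane.

- Merits: it is the most convergent of the four plans. The positions of hydroxyl, chain, methoxy and hydrogen follow from the mechanism and not from directing effects. The C4 hydroxyl appears free and unique, and the formyl carbon needs no redox adjustment.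
- Weak points: A4 is a furan with three different carbon substituents and A5 a sensitive alkoxyalkyne, and each needs a multistep synthesis. The cascade needs photolysis and then prolonged heating of a compound with a silyl ether and an acetal. Unmasking the aldehyde needs aqueous acid on a compound with the tertiary oxygen next to a free C4 phenol, which is the situation that closes the chroman. A benzyl ether must also be hydrogenolysed beside the aldehyde.
- Comparison: in regiochemical certainty this road is superior to the chosen plan, which relies on chelation-directed iodination in step 2. The chosen plan answers with commercial arene 1, which already has all three oxygens and the C3a substituent, with fewer steps overall and with an acid-free end game.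

**Alternative 3: ester-tethered C–H arylation through a coumestan lactone.** The cut is C2–C1′, the bond between the furan and the pendant aryl ring. Precursor A7 is an ester whose acyl part is a benzofuran-3-carboxylate with C2–H and whose alkoxy part is a 2-bromophenol. In the forward step, a palladium catalyst with a phosphine and a carbonate base inserts into the C–Br bond and metalates the acidic C2–H, and reductive elimination closes the six-membered lactone of coumestan A6.

- Merits: direct arylation at C2 of a benzofuran-3-carboxylate is dependable, the tether fixes the site, and the coupling is probably more reliable than a carbenoid insertion.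
- Weak points: the benzofuran core with its C4, C5 and C6 substituents must exist before the key step, so a separate furan ring synthesis is needed. The lactone oxygen of A6 sits where the target has a methoxy group. The key step must therefore be followed by reductive lactone opening, selective methylation of the freed phenol beside a benzylic alcohol, oxidation, hydrogenolysis of two benzyl ethers and desilylation, about twice the four steps that follow 16.
- Comparison: the chosen plan sets against the more reliable coupling a key step that creates the furan ring itself from an acyclic precursor, and a shorter end game with fewer kinds of deprotection.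

Key step: step 12

## Route

Remark on the chemistry: 16 is expected as a racemic mixture of cis and trans isomers and is used as such, because both stereocentres disappear in step 13.

Step 1
Reactants: 1 1-(2,6-dihydroxy-4-methoxyphenyl)ethanone
Product: 2 1-[2-(benzyloxy)-6-hydroxy-4-methoxyphenyl]ethanone
Conditions: BnBr, K2CO3, acetone, reflux
Reagents that add atoms: benzyl bromide, BrCc1ccccc1
Why: Williamson ether synthesis; 1 is symmetrical, so only one monoether can form, and the second hydroxyl stays hydrogen-bonded to the acetyl group and is alkylated much more slowly.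

Step 2
Reactants: 2 1-[2-(benzyloxy)-6-hydroxy-4-methoxyphenyl]ethanone
Product: 3 1-[6-(benzyloxy)-2-hydroxy-3-iodo-4-methoxyphenyl]ethanone
Conditions: N-iodosuccinimide, CF3CO2H (cat.), MeCN, 0 °C → rt
Reagents that add atoms: N-iodosuccinimide, O=C1CCC(=O)N1I
Why: Electrophilic aromatic iodination; in 2-hydroxy-4,6-dialkoxyacetophenones the chelated hydroxyl directs the electrophile to its own ortho position, here the carbon between hydroxyl and methoxy, and the unactivated benzyl ring does not react.

Step 3
Reactants: 3 1-[6-(benzyloxy)-2-hydroxy-3-iodo-4-methoxyphenyl]ethanone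
Product: 4 2-acetyl-3-(benzyloxy)-6-iodo-5-methoxyphenyl pivalate
Conditions: PivCl, Et3N, DMAP (cat.), CH2Cl2, 0 °C → reflux
Reagents that add atoms: pivaloyl chloride, CC(C)(C)C(=O)Cl
Why: DMAP-catalysed O-acylation of a phenol; the pivalate prevents furan formation in the alkyne coupling, resists the acid of step 4 and later shields the second ortho oxygen of the carbene precursor.

Step 4
Reactants: 4 2-acetyl-3-(benzyloxy)-6-iodo-5-methoxyphenyl pivalate
Product: 5 methyl 2-[6-(benzyloxy)-3-iodo-4-methoxy-2-(pivaloyloxy)phenyl]acetate
Conditions: PhI(OAc)2, H2SO4 (cat.), HC(OMe)3, rt → 50 °C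
Reagents that add atoms: trimethyl orthoformate, COC(OC)OC
Why: Oxidative 1,2-aryl migration of an aryl methyl ketone with a trivalent iodine reagent in acidic orthoformate; the enol ether is attacked at CH2 by the iodane, the ketal carbon keeps two methoxy groups, and the electron-rich aryl group shifts to CH2 as iodobenzene leaves, giving the methyl arylacetate.

Step 5
Reactants: 6 2-methylbut-3-yn-2-ol
Product: 7 triethyl[(2-methylbut-3-yn-2-yl)oxy]silane
Conditions: TESOTf, 2,6-lutidine, CH2Cl2, 0 °C
Reagents that add atoms: triethylsilyl trifluoromethanesulfonate, CC[Si](CC)(CC)OS(=O)(=O)C(F)(F)F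
Why: Silylation of a tertiary alcohol with a silyl triflate and a hindered pyridine base; the ether keeps the alcohol from eliminating later and from O–H insertion in step 12.

Step 6
Reactants: 5 methyl 2-[6-(benzyloxy)-3-iodo-4-methoxy-2-(pivaloyloxy)phenyl]acetate; 7 triethyl[(2-methylbut-3-yn-2-yl)oxy]silane
Product: 8 methyl 2-[6-(benzyloxy)-4-methoxy-3-{3-methyl-3-[(triethylsilyl)oxy]but-1-yn-1-yl}-2-(pivaloyloxy)phenyl]acetate
Conditions: PdCl2(PPh3)2 (cat.), CuI (cat.), Et3N, DMF, 60 °C
Reagents that add atoms: none
Why: Sonogashira coupling of an aryl iodide with a terminal alkyne; the ortho oxygen is acylated, so the aryl alkyne cannot cyclize to a furan.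

Step 7
Reactants: 8 methyl 2-[6-(benzyloxy)-4-methoxy-3-{3-methyl-3-[(triethylsilyl)oxy]but-1-yn-1-yl}-2-(pivaloyloxy)phenyl]acetate
Product: 10 methyl 2-[6-hydroxy-4-methoxy-3-{3-methyl-3-[(triethylsilyl)oxy]butyl}-2-(pivaloyloxy)phenyl]acetate, via saturated benzyl ether 9 (not isolated)
Conditions: H2 (1 atm), Pd/C, EtOAc, rt
Reagents that add atoms: none
Why: Heterogeneous hydrogenation saturates the alkyne first and then hydrogenolyses the benzyl aryl ether; pivalate, ester and silyl ether are inert in ethyl acetate, and the one phenol set free is the future O1.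

Step 8
Reactants: 11 4-hydroxy-2-methoxybenzaldehyde
Product: 12 2-methoxy-4-[(triisopropylsilyl)oxy]benzaldehyde
Conditions: TIPSCl, imidazole, DMF, rt
Reagents that add atoms: chlorotriisopropylsilane, CC(C)[Si](Cl)(C(C)C)C(C)C
Why: Silylation of a phenol with a silyl chloride and imidazole; the triisopropylsilyl ether tolerates the hydride, base and oxidants of the later steps.

Step 9
Reactants: 12 2-methoxy-4-[(triisopropylsilyl)oxy]benzaldehyde
Product: 13 {2-methoxy-4-[(triisopropylsilyl)oxy]phenyl}methanol
Conditions: NaBH4, MeOH, 0 °C
Reagents that add atoms: none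
Why: Borohydride reduction of an aryl aldehyde to the benzylic alcohol; the hindered aryl silyl ether is stable at this temperature.

Step 10
Reactants: 10 methyl 2-[6-hydroxy-4-methoxy-3-{3-methyl-3-[(triethylsilyl)oxy]butyl}-2-(pivaloyloxy)phenyl]acetate; 13 {2-methoxy-4-[(triisopropylsilyl)oxy]phenyl}methanol
Product: 14 methyl 2-[6-({2-methoxy-4-[(triisopropylsilyl)oxy]phenyl}methoxy)-4-methoxy-3-{3-methyl-3-[(triethylsilyl)oxy]butyl}-2-(pivaloyloxy)phenyl]acetate
Conditions: PPh3, DIAD, THF, 0 °C → rt
Reagents that add atoms: none
Why: Mitsunobu etherification of a phenol with a primary benzylic alcohol; the neutral conditions avoid the labile 2,4-dioxygenated benzyl halide and leave pivalate, ester and silyl ethers untouched.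

Step 11
Reactants: 14 methyl 2-[6-({2-methoxy-4-[(triisopropylsilyl)oxy]phenyl}methoxy)-4-methoxy-3-{3-methyl-3-[(triethylsilyl)oxy]butyl}-2-(pivaloyloxy)phenyl]acetate
Product: 15 methyl 2-diazo-2-[6-({2-methoxy-4-[(triisopropylsilyl)oxy]phenyl}methoxy)-4-methoxy-3-{3-methyl-3-[(triethylsilyl)oxy]butyl}-2-(pivaloyloxy)phenyl]acetate
Conditions: p-ABSA, DBU, MeCN, 0 °C → rt
Reagents that add atoms: 4-acetamidobenzenesulfonyl azide, CC(=O)Nc1ccc(cc1)S(=O)(=O)N=[N+]=[N-]
Why: Regitz diazo transfer from a sulfonyl azide to the DBU-generated enolate of an arylacetate, the standard entry to aryldiazoacetates.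

Step 12
Reactants: 15 methyl 2-diazo-2-[6-({2-methoxy-4-[(triisopropylsilyl)oxy]phenyl}methoxy)-4-methoxy-3-{3-methyl-3-[(triethylsilyl)oxy]butyl}-2-(pivaloyloxy)phenyl]acetate
Product: 16 methyl 2-{2-methoxy-4-[(triisopropylsilyl)oxy]phenyl}-6-methoxy-5-{3-methyl-3-[(triethylsilyl)oxy]butyl}-4-(pivaloyloxy)-2,3-dihydro-1-benzofuran-3-carboxylate (racemic; cis and trans isomers)
Conditions: Rh2(OAc)4 (1 mol%), CH2Cl2, 40 °C, slow addition of 15
Reagents that add atoms: none
Why: Dirhodium tetraacetate takes up the diazo carbon and expels dinitrogen to give an electrophilic aryl(methoxycarbonyl) carbenoid bound to the catalyst. The carbenoid inserts into a C–H bond of the ortho aryloxymethyl group through a concerted, asynchronous three-centre transition state with hydride-transfer character, and the positive charge building at that carbon is stabilized by the O1 lone pair and by the 2-methoxy-4-silyloxyphenyl ring. The closest known reaction type is the dirhodium-catalysed intramolecular C–H insertion of aryldiazoacetates into ortho benzyl ethers, which gives 2-aryl-2,3-dihydrobenzofuran-3-carboxylates. The furan ring (C3, C3a, C7a, O1, C2) closes as a five-membered ring by 1,5-insertion, with C2–C3 as the only new skeletal bond. The stereocentres C2 and C3 are set in the same event; their relative configuration is governed by the substrate in the catalyst-bound transition state (cis expected kinetically, trans by later epimerization at C3), and the achiral catalyst gives a racemate. Neither centre needs control, because both are removed in step 13. The step needs site selectivity, and the substrate provides it: the only activated C–H within reach is the O1 benzylic CH2, the other ortho oxygen carries a pivalate with no C–H in range, the chain alcohol is silylated so O–H insertion is excluded, and C7–H is an unreactive aryl C–H. Slow addition at high dilution suppresses bimolecular carbene coupling.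

Step 13
Reactants: 16 methyl 2-{2-methoxy-4-[(triisopropylsilyl)oxy]phenyl}-6-methoxy-5-{3-methyl-3-[(triethylsilyl)oxy]butyl}-4-(pivaloyloxy)-2,3-dihydro-1-benzofuran-3-carboxylate
Product: 17 methyl 2-{2-methoxy-4-[(triisopropylsilyl)oxy]phenyl}-6-methoxy-5-{3-methyl-3-[(triethylsilyl)oxy]butyl}-4-(pivaloyloxy)-1-benzofuran-3-carboxylate
Conditions: DDQ, 1,4-dioxane, 80 °C
Reagents that add atoms: none
Why: Quinone dehydrogenation; hydride abstraction from C2–H, activated by O1 and the 2,4-dioxygenated aryl ring, followed by loss of the acidic C3 proton, aromatizes the furan and removes both stereocentres, as known for 2-aryl-2,3-dihydrobenzofuran-3-carboxylates.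

Step 14
Reactants: 17 methyl 2-{2-methoxy-4-[(triisopropylsilyl)oxy]phenyl}-6-methoxy-5-{3-methyl-3-[(triethylsilyl)oxy]butyl}-4-(pivaloyloxy)-1-benzofuran-3-carboxylate
Product: 18 3-(hydroxymethyl)-6-methoxy-2-{2-methoxy-4-[(triisopropylsilyl)oxy]phenyl}-5-{3-methyl-3-[(triethylsilyl)oxy]butyl}-1-benzofuran-4-ol
Conditions: i-Bu2AlH (excess), CH2Cl2, −78 → 0 °C; aq. potassium sodium tartrate
Reagents that add atoms: none
Why: Aluminium hydride reduction; the conjugated ester goes to the primary alcohol and the aryl pivalate is cleaved reductively in the same pot, while the silyl ethers are stable; 18 is used without delay because it is an ionizable hydroxymethyl phenol.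

Step 15
Reactants: 18 3-(hydroxymethyl)-6-methoxy-2-{2-methoxy-4-[(triisopropylsilyl)oxy]phenyl}-5-{3-methyl-3-[(triethylsilyl)oxy]butyl}-1-benzofuran-4-ol
Product: 19 4-hydroxy-6-methoxy-2-{2-methoxy-4-[(triisopropylsilyl)oxy]phenyl}-5-{3-methyl-3-[(triethylsilyl)oxy]butyl}-1-benzofuran-3-carbaldehyde
Conditions: MnO2 (excess), CH2Cl2, rt
Reagents that add atoms: none
Why: Manganese dioxide oxidation of an activated heterobenzylic alcohol to the aldehyde, which is stabilized by a hydrogen bond to the C4 hydroxyl; unactivated positions and silyl ethers are untouched.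

Step 16
Reactants: 19 4-hydroxy-6-methoxy-2-{2-methoxy-4-[(triisopropylsilyl)oxy]phenyl}-5-{3-methyl-3-[(triethylsilyl)oxy]butyl}-1-benzofuran-3-carbaldehyde
Product: 20 4-hydroxy-2-(4-hydroxy-2-methoxyphenyl)-5-(3-hydroxy-3-methylbutyl)-6-methoxy-1-benzofuran-3-carbaldehyde
Conditions: Bu4NF, THF, 0 °C → rt
Reagents that add atoms: none
Why: Fluoride cleavage of the aryl and the tertiary alkyl silyl ether under non-acidic conditions, so that the tertiary alcohol neither eliminates nor closes a chroman ring onto the C4 phenol.

## Compound list

1 | 1-(2,6-dihydroxy-4-methoxyphenyl)ethanone | CC(=O)c1c(O)cc(OC)cc1O | starting material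
2 | 1-[2-(benzyloxy)-6-hydroxy-4-methoxyphenyl]ethanone | CC(=O)c1c(O)cc(OC)cc1OCc1ccccc1 | intermediate
3 | 1-[6-(benzyloxy)-2-hydroxy-3-iodo-4-methoxyphenyl]ethanone | CC(=O)c1c(O)c(I)c(OC)cc1OCc1ccccc1 | intermediate
4 | 2-acetyl-3-(benzyloxy)-6-iodo-5-methoxyphenyl pivalate | CC(=O)c1c(OC(=O)C(C)(C)C)c(I)c(OC)cc1OCc1ccccc1 | intermediate
5 | methyl 2-[6-(benzyloxy)-3-iodo-4-methoxy-2-(pivaloyloxy)phenyl]acetate | COC(=O)Cc1c(OC(=O)C(C)(C)C)c(I)c(OC)cc1OCc1ccccc1 | intermediate
6 | 2-methylbut-3-yn-2-ol | CC(C)(O)C#C | starting material
7 | triethyl[(2-methylbut-3-yn-2-yl)oxy]silane | C#CC(C)(C)O[Si](CC)(CC)CC | intermediate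
8 | methyl 2-[6-(benzyloxy)-4-methoxy-3-{3-methyl-3-[(triethylsilyl)oxy]but-1-yn-1-yl}-2-(pivaloyloxy)phenyl]acetate | COC(=O)Cc1c(OC(=O)C(C)(C)C)c(C#CC(C)(C)O[Si](CC)(CC)CC)c(OC)cc1OCc1ccccc1 | intermediate
9 | methyl 2-[6-(benzyloxy)-4-methoxy-3-{3-methyl-3-[(triethylsilyl)oxy]butyl}-2-(pivaloyloxy)phenyl]acetate | COC(=O)Cc1c(OC(=O)C(C)(C)C)c(CCC(C)(C)O[Si](CC)(CC)CC)c(OC)cc1OCc1ccccc1 | intermediate (not isolated)
10 | methyl 2-[6-hydroxy-4-methoxy-3-{3-methyl-3-[(triethylsilyl)oxy]butyl}-2-(pivaloyloxy)phenyl]acetate | COC(=O)Cc1c(OC(=O)C(C)(C)C)c(CCC(C)(C)O[Si](CC)(CC)CC)c(OC)cc1O | intermediate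
11 | 4-hydroxy-2-methoxybenzaldehyde | COc1cc(O)ccc1C=O | starting material
12 | 2-methoxy-4-[(triisopropylsilyl)oxy]benzaldehyde | COc1cc(O[Si](C(C)C)(C(C)C)C(C)C)ccc1C=O | intermediate
13 | {2-methoxy-4-[(triisopropylsilyl)oxy]phenyl}methanol | COc1cc(O[Si](C(C)C)(C(C)C)C(C)C)ccc1CO | intermediate
14 | methyl 2-[6-({2-methoxy-4-[(triisopropylsilyl)oxy]phenyl}methoxy)-4-methoxy-3-{3-methyl-3-[(triethylsilyl)oxy]butyl}-2-(pivaloyloxy)phenyl]acetate | COC(=O)Cc1c(OCc2ccc(O[Si](C(C)C)(C(C)C)C(C)C)cc2OC)cc(OC)c(CCC(C)(C)O[Si](CC)(CC)CC)c1OC(=O)C(C)(C)C | intermediate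
15 | methyl 2-diazo-2-[6-({2-methoxy-4-[(triisopropylsilyl)oxy]phenyl}methoxy)-4-methoxy-3-{3-methyl-3-[(triethylsilyl)oxy]butyl}-2-(pivaloyloxy)phenyl]acetate | COC(=O)C(=[N+]=[N-])c1c(OCc2ccc(O[Si](C(C)C)(C(C)C)C(C)C)cc2OC)cc(OC)c(CCC(C)(C)O[Si](CC)(CC)CC)c1OC(=O)C(C)(C)C | intermediate
16 | methyl 2-{2-methoxy-4-[(triisopropylsilyl)oxy]phenyl}-6-methoxy-5-{3-methyl-3-[(triethylsilyl)oxy]butyl}-4-(pivaloyloxy)-2,3-dihydro-1-benzofuran-3-carboxylate (racemic; cis and trans isomers; no configuration assigned) | COC(=O)C1C(c2ccc(O[Si](C(C)C)(C(C)C)C(C)C)cc2OC)Oc2cc(OC)c(CCC(C)(C)O[Si](CC)(CC)CC)c(OC(=O)C(C)(C)C)c21 | intermediate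
17 | methyl 2-{2-methoxy-4-[(triisopropylsilyl)oxy]phenyl}-6-methoxy-5-{3-methyl-3-[(triethylsilyl)oxy]butyl}-4-(pivaloyloxy)-1-benzofuran-3-carboxylate | COC(=O)c1c(-c2ccc(O[Si](C(C)C)(C(C)C)C(C)C)cc2OC)oc2cc(OC)c(CCC(C)(C)O[Si](CC)(CC)CC)c(OC(=O)C(C)(C)C)c12 | intermediate
18 | 3-(hydroxymethyl)-6-methoxy-2-{2-methoxy-4-[(triisopropylsilyl)oxy]phenyl}-5-{3-methyl-3-[(triethylsilyl)oxy]butyl}-1-benzofuran-4-ol | OCc1c(-c2ccc(O[Si](C(C)C)(C(C)C)C(C)C)cc2OC)oc2cc(OC)c(CCC(C)(C)O[Si](CC)(CC)CC)c(O)c12 | intermediate
19 | 4-hydroxy-6-methoxy-2-{2-methoxy-4-[(triisopropylsilyl)oxy]phenyl}-5-{3-methyl-3-[(triethylsilyl)oxy]butyl}-1-benzofuran-3-carbaldehyde | O=Cc1c(-c2ccc(O[Si](C(C)C)(C(C)C)C(C)C)cc2OC)oc2cc(OC)c(CCC(C)(C)O[Si](CC)(CC)CC)c(O)c12 | intermediate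
20 | 4-hydroxy-2-(4-hydroxy-2-methoxyphenyl)-5-(3-hydroxy-3-methylbutyl)-6-methoxy-1-benzofuran-3-carbaldehyde (ebenfuran VI; achiral) | COc1cc(O)ccc1-c1oc2cc(OC)c(CCC(C)(C)O)c(O)c2c1C=O | target

## Step count and least certain steps

Total: 16 steps. Longest linear sequence: 13 steps (steps 1, 2, 3, 4, 6, 7, 10, 11, 12, 13, 14, 15, 16, from 1 to 20). Steps 5, 8 and 9 prepare the two side fragments.

**Step 12 (key step).** The carbenoid may be diverted before it inserts. Possible diversions are attack of the neighbouring pivalate carbonyl oxygen on the carbene carbon (carbonyl ylide formation), O–H insertion into traces of water, and bimolecular carbene coupling if the diazo compound accumulates. The doubly ortho-substituted aryl group is twisted out of conjugation, which makes the carbenoid less stabilized and less selective. The fallback makes the same C2–C3 bond by acyl transfer and sets out from phenol 10. Aldehyde 12 is oxidized (NaClO2, NaH2PO4, 2-methylbut-2-ene, Pinnick oxidation) to 2-methoxy-4-[(triisopropylsilyl)oxy]benzoic acid F1. F1 acylates the phenol of 10 (DCC, DMAP) to give 2-(2-methoxy-2-oxoethyl)-5-methoxy-4-{3-methyl-3-[(triethylsilyl)oxy]butyl}-3-(pivaloyloxy)phenyl 2-methoxy-4-[(triisopropylsilyl)oxy]benzoate F2. LiN(SiMe3)2 in THF at −78 °C then moves the aroyl group from oxygen to the ester α-carbon (an intramolecular Claisen condensation related to the Baker–Venkataraman rearrangement). This gives methyl 2-[6-hydroxy-4-methoxy-3-{3-methyl-3-[(triethylsilyl)oxy]butyl}-2-(pivaloyloxy)phenyl]-3-{2-methoxy-4-[(triisopropylsilyl)oxy]phenyl}-3-oxopropanoate F3. Cyclodehydration of F3 (PPTS, toluene, heat) gives benzofuran ester 17, where the fallback rejoins the route; it replaces steps 11 to 13.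

**Step 4.** Ketalization of the doubly ortho-substituted ketone may be slow, so that α-oxygenation without aryl shift competes. The acid may also remove iodine from the electron-rich ring by ipso-protonation. The fallback is a Wolff homologation and sets out from ketone 4. Trifluoroacetylation of the ketone enolate (LiN(SiMe3)2, CF3CO2CH2CF3, THF, −78 °C) gives 3-(benzyloxy)-6-iodo-5-methoxy-2-(4,4,4-trifluoro-3-oxobutanoyl)phenyl pivalate F4. Detrifluoroacetylative diazo transfer (MsN3, Et3N, MeCN) gives 3-(benzyloxy)-2-(diazoacetyl)-6-iodo-5-methoxyphenyl pivalate F5. Wolff rearrangement of F5 in methanol (PhCO2Ag, Et3N) gives arylacetate 5, where it rejoins the route.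

**Step 11.** The crowded, twisted arylacetate is weakly acidic, so diazo transfer may stop short. Under prolonged base the pivaloyl group may migrate from oxygen to the enolate carbon. The fallback activates the ester first and sets out from 14. Kinetic enolization and trifluoroacetylation (LiN(SiMe3)2, CF3CO2CH2CF3, THF, −78 °C) give methyl 4,4,4-trifluoro-2-[6-({2-methoxy-4-[(triisopropylsilyl)oxy]phenyl}methoxy)-4-methoxy-3-{3-methyl-3-[(triethylsilyl)oxy]butyl}-2-(pivaloyloxy)phenyl]-3-oxobutanoate F6. This much more acidic compound undergoes deacylative diazo transfer (MsN3, Et3N, MeCN) to give 15, where it rejoins the route.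

**Step 13.** Hydride abstraction next to the ester may be sluggish. The quinone may then over-oxidize the C5 benzylic methylene, which lies para to O1. The fallback is an enolate-based dehydrogenation and sets out from 16. Deprotonation at C3 (LiN(SiMe3)2, THF, −78 °C) and trapping with PhSeBr give methyl 2-{2-methoxy-4-[(triisopropylsilyl)oxy]phenyl}-6-methoxy-5-{3-methyl-3-[(triethylsilyl)oxy]butyl}-3-(phenylselanyl)-4-(pivaloyloxy)-2,3-dihydro-1-benzofuran-3-carboxylate F7. Oxidation with H2O2 and syn elimination of the selenoxide toward C2–H give 17, where it rejoins the route.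

**Step 2.** Iodination may occur at the other free ring carbon, para to the hydroxyl, or twice. The fallback reverses the order and sets out from 1. Mono-iodination of the symmetrical diol (N-iodosuccinimide, 1 equiv) can give only 1-(2,6-dihydroxy-3-iodo-4-methoxyphenyl)ethanone F8. Monobenzylation of F8 (BnBr, K2CO3, acetone) at the less hindered hydroxyl remote from iodine gives 3, where it rejoins the route.

## Further compounds

F1 | step 12 | 2-methoxy-4-[(triisopropylsilyl)oxy]benzoic acid | COc1cc(O[Si](C(C)C)(C(C)C)C(C)C)ccc1C(=O)O
F2 | step 12 | 2-(2-methoxy-2-oxoethyl)-5-methoxy-4-{3-methyl-3-[(triethylsilyl)oxy]butyl}-3-(pivaloyloxy)phenyl 2-methoxy-4-[(triisopropylsilyl)oxy]benzoate | COC(=O)Cc1c(OC(=O)c2ccc(O[Si](C(C)C)(C(C)C)C(C)C)cc2OC)cc(OC)c(CCC(C)(C)O[Si](CC)(CC)CC)c1OC(=O)C(C)(C)C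
F3 | step 12 | methyl 2-[6-hydroxy-4-methoxy-3-{3-methyl-3-[(triethylsilyl)oxy]butyl}-2-(pivaloyloxy)phenyl]-3-{2-methoxy-4-[(triisopropylsilyl)oxy]phenyl}-3-oxopropanoate | COC(=O)C(C(=O)c1ccc(O[Si](C(C)C)(C(C)C)C(C)C)cc1OC)c1c(O)cc(OC)c(CCC(C)(C)O[Si](CC)(CC)CC)c1OC(=O)C(C)(C)C
F4 | step 4 | 3-(benzyloxy)-6-iodo-5-methoxy-2-(4,4,4-trifluoro-3-oxobutanoyl)phenyl pivalate | O=C(CC(=O)c1c(OC(=O)C(C)(C)C)c(I)c(OC)cc1OCc1ccccc1)C(F)(F)F
F5 | step 4 | 3-(benzyloxy)-2-(diazoacetyl)-6-iodo-5-methoxyphenyl pivalate | [N-]=[N+]=CC(=O)c1c(OC(=O)C(C)(C)C)c(I)c(OC)cc1OCc1ccccc1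
F6 | step 11 | methyl 4,4,4-trifluoro-2-[6-({2-methoxy-4-[(triisopropylsilyl)oxy]phenyl}methoxy)-4-methoxy-3-{3-methyl-3-[(triethylsilyl)oxy]butyl}-2-(pivaloyloxy)phenyl]-3-oxobutanoate | COC(=O)C(C(=O)C(F)(F)F)c1c(OCc2ccc(O[Si](C(C)C)(C(C)C)C(C)C)cc2OC)cc(OC)c(CCC(C)(C)O[Si](CC)(CC)CC)c1OC(=O)C(C)(C)C
F7 | step 13 | methyl 2-{2-methoxy-4-[(triisopropylsilyl)oxy]phenyl}-6-methoxy-5-{3-methyl-3-[(triethylsilyl)oxy]butyl}-3-(phenylselanyl)-4-(pivaloyloxy)-2,3-dihydro-1-benzofuran-3-carboxylate (racemic) | COC(=O)C1([Se]c2ccccc2)C(c2ccc(O[Si](C(C)C)(C(C)C)C(C)C)cc2OC)Oc2cc(OC)c(CCC(C)(C)O[Si](CC)(CC)CC)c(OC(=O)C(C)(C)C)c21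
F8 | step 2 | 1-(2,6-dihydroxy-3-iodo-4-methoxyphenyl)ethanone | CC(=O)c1c(O)cc(OC)c(I)c1O
A1 | alternative 1 | methyl 4-(benzyloxy)-2-[4-(benzyloxy)-2-methoxyphenyl]-5-(3-hydroxy-3-methylbutyl)-6-methoxy-1-benzofuran-3-carboxylate | COC(=O)c1c(-c2ccc(OCc3ccccc3)cc2OC)oc2cc(OC)c(CCC(C)(C)O)c(OCc3ccccc3)c12
A2 | alternative 1 | 4-(benzyloxy)-3'-[4-(benzyloxy)-2-methoxyphenyl]-5-(3-hydroxy-3-methylbutyl)-6-methoxy-2H-spiro[1-benzofuran-3,2'-oxiran]-2-one (racemic) | O=C1Oc2cc(OC)c(CCC(C)(C)O)c(OCc3ccccc3)c2C14OC4c1ccc(OCc2ccccc2)cc1OC
A3 | alternative 2 | 2-[4-(benzyloxy)-2-methoxyphenyl]-3-(1,3-dioxolan-2-yl)-6-methoxy-5-{3-methyl-3-[(triethylsilyl)oxy]butyl}-1-benzofuran-4-ol | COc1cc(OCc2ccccc2)ccc1-c1oc2cc(OC)c(CCC(C)(C)O[Si](CC)(CC)CC)c(O)c2c1C1OCCO1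
A4 | alternative 2 | 1-{5-[4-(benzyloxy)-2-methoxyphenyl]-4-(1,3-dioxolan-2-yl)furan-2-yl}-2-diazoethan-1-one | [N-]=[N+]=CC(=O)c1cc(C2OCCO2)c(-c2ccc(OCc3ccccc3)cc2OC)o1
A5 | alternative 2 | triethyl[(6-methoxy-2-methylhex-5-yn-2-yl)oxy]silane | COC#CCCC(C)(C)O[Si](CC)(CC)CC
A6 | alternative 3 | 3,7-bis(benzyloxy)-9-methoxy-8-{3-methyl-3-[(triethylsilyl)oxy]butyl}-6H-[1]benzofuro[3,2-c]chromen-6-one | O=C1Oc2cc(OCc3ccccc3)ccc2-c2oc3cc(OC)c(CCC(C)(C)O[Si](CC)(CC)CC)c(OCc4ccccc4)c3c12
A7 | alternative 3 | 5-(benzyloxy)-2-bromophenyl 4-(benzyloxy)-6-methoxy-5-{3-methyl-3-[(triethylsilyl)oxy]butyl}-1-benzofuran-3-carboxylate | O=C(Oc1cc(OCc2ccccc2)ccc1Br)c1coc2cc(OC)c(CCC(C)(C)O[Si](CC)(CC)CC)c(OCc3ccccc3)c12
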